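**Assumptions:** the TBS ether **2** and the styrene **6** are bought as catalogue compounds. Atom labels: THF ring O1, C2 (aryl), C3 (CH2OH), C4, C5 (CH2); C7 is the carbinol carbon on C4. The route is a paper design; none of it has been run.

## Retrosynthetic overview

1. Target **9** ⇐ cleavage of the one remaining aryl silyl ether of **8**.
2. **8** ⇐ epoxy cinnamyl ether **7**: a Ti(III)/photoredox 5-exo radical cyclization makes the C3–C4 bond and the THF (the only ring formed); the benzylic radical is borylated and oxidised to the C7–OH.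
3. **7** ⇐ allyl ether **5** + styrene **6** by cross-metathesis; **5** ⇐ O-allylation of epoxy alcohol **4**.
4. **4** ⇐ chelation-controlled reduction of epoxy ketone **3** ⇐ aryllithium from **2** + methyl (S)-glycidate **1**.
5. **1** is the only chiral material; its three carbons become C2, C3 and the CH2OH carbon.

## Route

**Step 1**
Reactants: **1** methyl (S)-glycidate; **2** (4-bromo-2-methoxyphenoxy)(tert-butyl)dimethylsilane
Product: **3** [4-(TBSO)-3-methoxyphenyl][(2S)-oxiran-2-yl]methanone
Conditions: **2**, n-BuLi, THF, −78 °C; cannulate into **1** (1.2 equiv), THF, −78 °C; NH4Cl quench at −78 °C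
Reagents that add atoms: none
Why: Br/Li exchange then nucleophilic acyl substitution; the Li-chelated tetrahedral intermediate of the α-oxygenated ester should hold at −78 °C so the ketone is released only on quench, and the epoxide stereocenter is not enolisable.

**Step 2**
Reactants: **3**
Product: **4** (R)-[4-(TBSO)-3-methoxyphenyl][(2S)-oxiran-2-yl]methanol
Conditions: Zn(BH4)2, Et2O, −20 → 0 °C
Reagents that add atoms: none
Why: chelation-controlled (Cram-cyclic, Oishi–Nakata) reduction of an α,β-epoxy ketone: Zn bridges C=O and the epoxide O and hydride adds from the α-H side, giving the erythro (R)-carbinol, typically >95:5 for this substrate class.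

**Step 3**
Reactants: **4**
Product: **5** tert-butyl{2-methoxy-4-[(R)-[(2S)-oxiran-2-yl](prop-2-enyloxy)methyl]phenoxy}dimethylsilane
Conditions: allyl bromide (3 equiv), cat. TBAI, THF, 0 °C, NaH added last
Reagents that add atoms: allyl bromide, C=CCBr
Why: Williamson etherification with the alkoxide trapped in situ by excess allyl bromide, so Payne rearrangement should not compete; no stereocenter is touched.

**Step 4**
Reactants: **5**; **6** 4-ethenyl-2-methoxyphenyl acetate (3 equiv)
Product: **7** 4-[(1E)-3-{(R)-[4-(TBSO)-3-methoxyphenyl][(2S)-oxiran-2-yl]methoxy}prop-1-enyl]-2-methoxyphenyl acetate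
Conditions: Hoveyda–Grubbs II (5 mol%), 1,4-benzoquinone (10 mol%), CH2Cl2, 40 °C
Reagents that add atoms: none
Why: olefin cross-metathesis of an allyl ether with a styrene is E-selective and tolerates the epoxide, silyl ether and acetate; benzoquinone suppresses allyl-to-propenyl isomerisation.

**Step 5**
Reactants: **7**
Product: **8** (2S,3R,4R)-2-[4-(TBSO)-3-methoxyphenyl]-3-(hydroxymethyl)-4-[(R)-hydroxy(4-hydroxy-3-methoxyphenyl)methyl]tetrahydrofuran
Conditions: Cp2TiCl2 (10 mol%), 4CzIPN (2 mol%), Hantzsch ester (20 mol%), B2cat2 (3 equiv), THF/DMAc, blue LEDs, rt; then NaBO3·4H2O, THF/H2O, rt (oxidises C–B, also cleaves the aryl acetate)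
Reagents that add atoms: sodium perborate (oxygen of the C7–OH), [Na+].[Na+].O[B-]1(O)OO[B-](O)(O)OO1. B2cat2 (O1c2ccccc2OB1B1Oc2ccccc2O1) supplies boron only transiently.
Why: Proposed new method: photogenerated Cp2Ti(III)Cl opens the epoxide homolytically at C3; the β-titanoxy radical closes 5-exo-trig onto the cinnamyl alkene through a Beckwith–Houk chair with the C2 aryl pseudo-equatorial (2,3-trans, 3,4-cis; C3–C4 bond and ring); the benzylic C7 radical, held with C4–H eclipsing the aryl, is borylated by DMAc-ligated B2cat2 on the face anti to the C3 branch, which gives 7R after stereoretentive C–B oxidation, and the expelled boryl radical returns Ti(IV)–OR to Ti(III) as RO–Bcat; closest known reactions are the Nugent–RajanBabu/Gansäuer Ti(III) epoxide–alkene radical cyclization (photoredox-regenerated Ti; used reductively by Roy for lariciresinol-type lignans) and Aggarwal/Studer radical borylation/carboboration with B2cat2.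

**Step 6**
Reactants: **8**
Product: **9** target
Conditions: TBAF/AcOH (1:1), THF, 0 °C → rt; pH 7 work-up
Reagents that add atoms: none
Why: fluoride cleavage of the aryl silyl ether under buffered, non-acidic conditions, so the two p-hydroxybenzylic C–O bonds (C2–O1 and C7–OH) are not ionised and no furofuran closure or epimerisation occurs.

## Compound list

1 | methyl (2S)-oxirane-2-carboxylate | COC(=O)[C@@H]1CO1 | starting material
2 | (4-bromo-2-methoxyphenoxy)(tert-butyl)dimethylsilane | COc1cc(Br)ccc1O[Si](C)(C)C(C)(C)C | starting material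
3 | [4-(tert-butyldimethylsilyloxy)-3-methoxyphenyl][(2S)-oxiran-2-yl]methanone | COc1cc(C(=O)[C@@H]2CO2)ccc1O[Si](C)(C)C(C)(C)C | intermediate
4 | (R)-[4-(tert-butyldimethylsilyloxy)-3-methoxyphenyl][(2S)-oxiran-2-yl]methanol | COc1cc([C@@H](O)[C@@H]2CO2)ccc1O[Si](C)(C)C(C)(C)C | intermediate
5 | allyl ether of 4 (carbinol R, epoxide S) | COc1cc([C@@H](OCC=C)[C@@H]2CO2)ccc1O[Si](C)(C)C(C)(C)C | intermediate
6 | 4-ethenyl-2-methoxyphenyl acetate | CC(=O)Oc1ccc(C=C)cc1OC | starting material
7 | (E)-4-acetoxy-3-methoxycinnamyl ether of 4 | COc1cc([C@@H](OC/C=C/c3ccc(OC(C)=O)c(OC)c3)[C@@H]2CO2)ccc1O[Si](C)(C)C(C)(C)C | intermediate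
8 | (2S,3R,4R)-2-[4-(TBSO)-3-methoxyphenyl]-3-(hydroxymethyl)-4-[(R)-hydroxy(4-hydroxy-3-methoxyphenyl)methyl]tetrahydrofuran | COc1cc([C@H]2OC[C@H]([C@@H](O)c3ccc(O)c(OC)c3)[C@@H]2CO)ccc1O[Si](C)(C)C(C)(C)C | intermediate
9 | 4-[(2S,3R,4R)-4-[(R)-hydroxy(4-hydroxy-3-methoxyphenyl)methyl]-3-(hydroxymethyl)oxolan-2-yl]-2-methoxyphenol | COc1cc([C@H]2OC[C@H]([C@@H](O)c3ccc(O)c(OC)c3)[C@@H]2CO)ccc1O | target

## Summary

Total steps: 6. Longest linear sequence: 6 (from **1**).

Steps most likely to fail, with fallbacks:

1. **Step 5 (new borylative cyclization).** Risks are slow borylation of the stabilised benzylic radical, reduction to the C7-H2 (lariciresinol-type) product, or low selectivity at C7. Fallback with known chemistry: make the 3-arylprop-2-ynyl ether of **4** (propargyl bromide, then Sonogashira with the 4-iodo-2-methoxyphenyl silyl ether). Run the established Ti(III) epoxide–alkyne 5-exo-dig radical cyclization to the (E)-3-benzylidene-THF. Then hydroborate/oxidise (BH3·SMe2; NaBO3): syn H/OH addition on the face anti to the C3 CH2OH sets the same C4 and C7 configurations.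

2. **Step 1 (aryllithium on the glycidate ester).** Risks are over-addition and epoxide opening. Fallback: set the benzylic stereocenter by Felkin–Anh (anti) addition of the aryl Grignard to (S)-glyceraldehyde acetonide and separate the anti adduct. O-allylate, then unveil the epoxide (AcOH/H2O; TsCl; K2CO3). This gives **5** directly.

3. **Step 4 (cross-metathesis).** Risks are styrene homodimerisation and allyl-ether isomerisation. Fallback: drop the metathesis and alkylate **4** directly with (E)-4-(TBSO)-3-methoxycinnamyl bromide (from ethyl ferulate: TBSCl; DIBAL-H; CBr4/PPh3). Both silyl ethers then come off in the final step.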